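**Retrosynthetic overview**

1. Ring atoms are called C1 (CH–OAc), C2 (CH–OBz), C3=C4, C5 (C=O) and C6 (C(OH)CH2OBz). The enone goes back to the saturated ketone 8 (late C3–C4 dehydrogenation), the acetate to alcohol 7, and the C1 carbinol to the C1 ketone of the 2-hydroxy-1,3-dione 6.
2. Key disconnection, a [3+3] annulation that closes the only ring in one operation: C2–C3 by Michael addition and C5–C6 by a carbene-catalysed crossed acyloin (benzoin) closure. The partners are acrolein (C3–C4–C5) and the achiral, symmetrical diketone 3 (C2–C1–C6 plus the CH2OBz arm, both benzoates already in place).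
3. Enabling feature: the tertiary α-ketol of the six-membered ring, i.e. the ring carbonyl C5 bonded directly to the hydroxylated quaternary C6 (an acyloin), lying 1,3 to the benzoyloxy carbon C2 across C1. With C1 raised to a ketone, C2–H becomes an acidic Michael donor and C6 an activated carbonyl acceptor.
4. Diketone 3 comes from 1,4-dibromobutane-2,3-dione and sodium benzoate. C6 is set by the chiral carbene, C2 by equilibration, C1 by substrate-controlled hydride delivery.

Key step: step 2

Assumption: the (5aS,10bR) antipode of the triazolium salt is written as the one that delivers the (R)-carbinol of 6; if the sense of induction proves opposite, the enantiomeric salt is used.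

**Route**

Step 1
Reactants: 1 1,4-dibromobutane-2,3-dione; 2 sodium benzoate
Product: 3 2,3-dioxobutane-1,4-diyl dibenzoate
Conditions: 2 (2.2 equiv), DMF, 0 °C to rt
Reagents that add atoms: none
Why: Twofold SN2 displacement of the activated α-bromo ketone carbons by the carboxylate (phenacyl-ester-type O-alkylation) should be fast and clean under these weakly basic conditions, and no stereocentre is formed.

Step 2
Reactants: 3 2,3-dioxobutane-1,4-diyl dibenzoate; 4 acrolein (prop-2-enal)
Product: 6 [(1R,3R)-3-(benzoyloxy)-1-hydroxy-2,6-dioxocyclohexyl]methyl benzoate, via Michael adduct 5 (not isolated)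
Conditions: 4 (1.2 equiv, slow addition), (5aS,10bR)-5a,10b-dihydro-2-(pentafluorophenyl)-4H,6H-indeno[2,1-b][1,2,4]triazolo[4,3-d][1,4]oxazinium tetrafluoroborate (10 mol %), i-Pr2NEt (20 mol %), CH2Cl2, 0 °C to rt
Reagents that add atoms: none
Why: Proposed new method: the amine base enolises symmetrical 3 at one of its two equivalent benzoyloxymethylene carbons and the enolate adds to acrolein (Michael addition, first bond: C2–C3) to give keto aldehyde 5; the triazolylidene carbene freed from the salt by the same base then adds to the aldehyde, the resulting hydroxy-enamine (acyl anion equivalent) attacks the distal ketone carbonyl in a 6-exo-trig closure and the carbene is released (crossed benzoin, second bond: C5–C6, the only ring closed). The closest known reaction type is the one-pot Michael–crossed-benzoin cascade of 1,3-dicarbonyl compounds with enals under base/carbene catalysis, which closes α-hydroxycyclopentanones, together with carbene-catalysed crossed acyloin additions of aldehydes to α-diketones, which give the same 2-hydroxy-1,3-dione unit; new here are the six-membered closure and the acyclic α-acyloxy 1,2-diketone. The quaternary carbinol centre (C6) is set by the chiral aminoindanol-derived carbene, which differentiates the faces of the ketone in the carbon–carbon bond-forming step; the benzoyloxy-bearing centre (C2) is α to the surviving C1 carbonyl, hence labile, and should settle trans to the hydroxyl, the arrangement that places both the benzoyloxy and the benzoyloxymethyl group equatorial. The selectivity needed is closure onto the distal rather than the proximal carbonyl (six- versus five-membered ring): the distal carbonyl carries only a CH2 group and is the less hindered, and since acyloin formation is reversible under the carbene the less strained six-membered α-ketol should accumulate. Slow addition of acrolein should keep its carbene-initiated polymerisation and a second Michael addition in check.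

Step 3
Reactants: 6 [(1R,3R)-3-(benzoyloxy)-1-hydroxy-2,6-dioxocyclohexyl]methyl benzoate
Product: 7 [(1S,2S,3R)-3-(benzoyloxy)-1,2-dihydroxy-6-oxocyclohexyl]methyl benzoate
Conditions: NaBH4 (0.3 equiv), CH2Cl2/MeOH (4:1), −78 °C, then aq NH4Cl
Reagents that add atoms: none
Why: Hydride reduction with a small, non-chelating borohydride: of the two ketones the C1 carbonyl, flanked by two oxygen-bearing carbons, is the more electrophilic, and in the chair that holds the benzoyloxy and benzoyloxymethyl groups equatorial the hydride should enter axially, anti to the axial C6–O bond, which gives the equatorial C1 alcohol cis to the tertiary hydroxyl and trans to the benzoate and at the same time ends the lability of C2.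

Step 4
Reactants: 7 [(1S,2S,3R)-3-(benzoyloxy)-1,2-dihydroxy-6-oxocyclohexyl]methyl benzoate
Product: 8 [(1S,2S,3R)-2-(acetyloxy)-3-(benzoyloxy)-1-hydroxy-6-oxocyclohexyl]methyl benzoate
Conditions: Ac2O, pyridine, 4-(dimethylamino)pyridine (cat), CH2Cl2, 0 °C
Reagents that add atoms: acetic anhydride, CC(=O)OC(C)=O
Why: Nucleophile-catalysed O-acylation: only the secondary C1 hydroxyl should react, the tertiary α-ketol hydroxyl being too hindered at 0 °C, and no stereocentre is touched.

Step 5
Reactants: 8 [(1S,2S,3R)-2-(acetyloxy)-3-(benzoyloxy)-1-hydroxy-6-oxocyclohexyl]methyl benzoate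
Product: 9 [(1S,5R,6S)-6-(acetyloxy)-5-(benzoyloxy)-1-hydroxy-2-oxocyclohex-3-en-1-yl]methyl benzoate (2-O-acetylzeylenone)
Conditions: 2-iodoxybenzoic acid (IBX, 1.5 equiv), 4-methoxypyridine N-oxide (1.5 equiv), DMSO, rt
Reagents that add atoms: none
Why: Ketone α,β-dehydrogenation with the hypervalent iodine oxidant IBX: the C5 ketone can enolise only towards C4 because C6 is quaternary, so the new double bond can only be C3=C4 (cis by the ring), and the room-temperature variant with the N-oxide ligand should spare the esters and the stereocentres.

**Compound list**

1 | 1,4-dibromobutane-2,3-dione | BrCC(=O)C(=O)CBr | starting material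
2 | sodium benzoate | [Na+].[O-]C(=O)c1ccccc1 | starting material
3 | 2,3-dioxobutane-1,4-diyl dibenzoate | O=C(COC(=O)c1ccccc1)C(=O)COC(=O)c1ccccc1 | intermediate
4 | acrolein (prop-2-enal) | C=CC=O | starting material
5 | 4,7-bis(benzoyloxy)-5,6-dioxoheptanal (Michael adduct, labile at C4, not isolated) | O=CCCC(OC(=O)c1ccccc1)C(=O)C(=O)COC(=O)c1ccccc1 | intermediate
6 | [(1R,3R)-3-(benzoyloxy)-1-hydroxy-2,6-dioxocyclohexyl]methyl benzoate | O=C1[C@H](OC(=O)c2ccccc2)CCC(=O)[C@]1(O)COC(=O)c1ccccc1 | intermediate
7 | [(1S,2S,3R)-3-(benzoyloxy)-1,2-dihydroxy-6-oxocyclohexyl]methyl benzoate | O[C@H]1[C@H](OC(=O)c2ccccc2)CCC(=O)[C@]1(O)COC(=O)c1ccccc1 | intermediate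
8 | [(1S,2S,3R)-2-(acetyloxy)-3-(benzoyloxy)-1-hydroxy-6-oxocyclohexyl]methyl benzoate | CC(=O)O[C@H]1[C@H](OC(=O)c2ccccc2)CCC(=O)[C@]1(O)COC(=O)c1ccccc1 | intermediate
9 | [(1S,5R,6S)-6-(acetyloxy)-5-(benzoyloxy)-1-hydroxy-2-oxocyclohex-3-en-1-yl]methyl benzoate (2-O-acetylzeylenone) | CC(=O)O[C@H]1[C@H](OC(=O)c2ccccc2)C=CC(=O)[C@]1(O)COC(=O)c1ccccc1 | target

Total step count: 5
Longest linear sequence: 5 steps (1 → 3 → 6 → 7 → 8 → 9)

**Steps most likely to fail**

1. Step 2 (Proposed new method). What may go wrong: the acyloin closure takes the proximal instead of the distal carbonyl, so that a five-membered ring forms, or the carbene is diverted by the diketone itself. The fallback uses known chemistry, sets out from 3 (with 4) and comes back at 6. Michael addition under Et3N alone gives 5, which is now isolated. Carbene-catalysed crossed benzoin in the five-membered mode established for δ-keto aldehydes gives 2-[(1S,2R)-2-(benzoyloxy)-1-hydroxy-5-oxocyclopentyl]-2-oxoethyl benzoate F1. A Lewis-acid-promoted α-ketol rearrangement (Al(Ot-Bu)3, toluene, rt to 60 °C) then shifts the ring acyl carbon from the carbinol carbon to the side-chain carbonyl carbon. This expands the ring, and within the aluminium chelate the carbinol configuration should be relayed to C6, returning 6.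

2. Step 3. What may go wrong: loss of site selectivity between the two ring carbonyls (over-reduction to the triol) or hydride delivery to the wrong face of C1. The fallback sets out from 6 and comes back at 7. Substrate control is replaced by catalyst control: asymmetric transfer hydrogenation with RuCl(p-cymene)[(S,S)-TsDPEN] (or its antipode, whichever is matched) in HCO2H/Et3N, CH2Cl2. This catalyst class reduces α-oxygenated ketones much faster than dialkyl ketones. Because C2 of 6 epimerises, the reduction runs as a dynamic kinetic resolution and both C2 epimers should converge on 7. No new compound is made.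

3. Step 5. What may go wrong: over-oxidation of the product enone to a dienone, or elimination of benzoic acid with aromatisation on prolonged exposure to the oxidant. The fallback sets out from 8 and comes back at 9. Acid-mediated α-selenenylation through the enol (PhSeCl, EtOAc, rt) should give [(1S,2S,3R)-2-(acetyloxy)-3-(benzoyloxy)-1-hydroxy-6-oxo-5-(phenylselanyl)cyclohexyl]methyl benzoate F2 as both epimers at the selenium-bearing carbon. Oxidation (H2O2, pyridine, CH2Cl2, 0 °C) and syn-elimination of the selenoxide, which can only remove a hydrogen from C3, should then give 9.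

**Further compounds**

F1 | step 2 | 2-[(1S,2R)-2-(benzoyloxy)-1-hydroxy-5-oxocyclopentyl]-2-oxoethyl benzoate | O=C1CC[C@@H](OC(=O)c2ccccc2)[C@@]1(O)C(=O)COC(=O)c1ccccc1
F0 | step 3 | none | none
F2 | step 5 | [(1S,2S,3R)-2-(acetyloxy)-3-(benzoyloxy)-1-hydroxy-6-oxo-5-(phenylselanyl)cyclohexyl]methyl benzoate (both C5 epimers) | CC(=O)O[C@H]1[C@H](OC(=O)c2ccccc2)CC([Se]c2ccccc2)C(=O)[C@]1(O)COC(=O)c1ccccc1
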